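# Proposed total synthesis of CNP0120049.2 (8-lavandulyl-3,5,7,2',4'-pentahydroxyflavone)

Flavonoid numbering is used throughout: O1, C2–C8a for the chromenone, primes for ring B, double primes for the side chain.

## Analysis of the target

The target is a flavonol, a 3-hydroxychromen-4-one. Its benzo ring A (C4a–C8a) carries hydroxyls at C5 and C7 and a lavandulyl chain at C8, its pyranone ring C carries the 3-hydroxyl, and C2 bears ring B, a 2,4-dihydroxyphenyl group. The only stereocentre is C2'' of the 5-methyl-2-(prop-1-en-2-yl)hex-4-enyl chain. It is S by the sequence rule but has the spatial arrangement of (R)-lavandulol, because the arylmethyl branch ranks below the isopropenyl group whereas the hydroxymethyl group ranks above it. It has no stereochemical partner in the molecule, so it has to be brought in as a single enantiomer and then left untouched. The side chain is a 1,5-diene that acid can cyclize, onto itself or onto the 7-hydroxyl, and that does not survive hydrogenation or late electrophilic oxidants and halogens. The five acidic hydroxyls make the flavonol easy to oxidize in base and air. The real difficulty is regiochemical: a non-allylic, β-branched primary alkyl group must sit at C8 and not at C6 or on oxygen, and neither a Claisen shift nor a phenolate C-alkylation can place it there cleanly. The strategy rests on the fact that ring A is a phloroglucinol fused to ring C through C4a–C8a. C5, C6, C7 and C8, with their two oxygens and the C8 substituent, are therefore the four carbons of a γ-alkylated acetoacetate in the form of its 1-methoxy-1,3-bis(silyloxy)diene. The nucleophilic terminus of that diene can bond only to C8a of a pyranone that already holds rings B and C.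

## Retrosynthetic reasoning

**23 ⇐ 22.** The last operation only removes three acetyl groups from O3, O2' and O4'. Acetates are chosen because they come off by mild methanolysis, which the 1,5-diene tolerates, and because they make ring B and the pyranone electron-poor, which two earlier steps need. A silyl-protected version was considered and set aside for the reason given under 10 ⇐ 8.

**22 ⇐ 10 + 18.** Ring A is cut at C4a–C5 and C8–C8a. This is the only cut that places the side chain by construction: the alkylated terminus of 18 can join only the unsubstituted pyranone carbon next to the ring oxygen of 10, and the ketene-acetal carbon can join only the bromine-bearing carbon. The forward reaction has to form both bonds and then lose the bromine with H-8a and the methoxy group with H-8. A 4-pyranone is a weak acceptor, so the carbonyl is O-silylated first and the annulation runs through pyrylium salt 19 and adduct 20 as a stepwise, polar [4+2] process. The gain is full convergence: all 25 carbons are assembled in one step with the C8 regiochemistry fixed.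

**18 ⇐ 16 ⇐ 15 ⇐ 12 + 13; 12 ⇐ 11.** The diene is the doubly silylated form of β-keto ester 15. The bond between the side-chain CH2 and the γ-carbon of 13 is cut, so the forward step is the alkylation of dianion 14 with iodide 12. The stereocentre is bought with 11 and lies one carbon away from every reacting centre on the way to 18.

**10 ⇐ 8 ⇐ 7.** The C5–Br bond is made last on the pyranone by addition–elimination. Acetylation of 7 to 8 comes first, because a free or silylated 2,4-dioxygenated phenyl ring would take up bromine faster than C5 of the pyranone. With acetates the order is reversed and C5 is the only nucleophilic carbon left.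

**7 ⇐ 6 ⇐ 5.** The pyranone is drawn from a furan by oxidative ring expansion. The ring-expanded product of an unsubstituted furyl carbinol lies two hydrogens below a 3-hydroxy-4-pyranone, so isomerization alone cannot deliver 7. The furan of 5 therefore carries bromine at C3. It reappears at C4 of 6 and is exchanged for oxygen when acid aromatizes the ring. The missing oxidation level is thus stored in the starting furan, and no second oxidant has to be used on a molecule that contains the electron-rich ring B. The acetal protecting groups fall in the same acid step.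

**5 ⇐ 2 + 3 (through 4); 2 ⇐ 1.** The carbinol carbon, the future C2, is formed by addition of furyllithium 4 to aldehyde 2, which is 1 with both phenols masked as acetals that tolerate the organolithium.

## Alternatives that were turned down

**Alternative 1:** The disconnection lies inside the side chain. An enzyme of the Baeyer–Villiger monooxygenase family, with cofactor recycling and air, would insert oxygen into one of the two enantiotopic acyl–CH2 bonds of 3-(prop-1-en-2-yl)cyclobutan-1-one A1 and give (4R)-4-(prop-1-en-2-yl)oxolan-2-one A2. Its CH2–O arm would become C1'' and its acyl arm would be extended to the prenyl unit, which leads to the equivalent of 11. In its favour, the stereocentre is made catalytically from an achiral ketone, 3-substituted cyclobutanones are a good substrate class for such enzymes, and the isopropenyl group is not epoxidized. On optical purity it is stronger than the chosen route, which depends on the quality of purchased 11. Against it, the step makes no bond of the flavonol. A1 has to be prepared, and A2 needs reduction and olefination before it reaches the stage at which step 7 starts. The C8 attachment stays unsolved. The chosen strategy buys the stereocentre and spends its risk on the regiochemical problem, which is the harder one.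

**Alternative 2:** Ring C is cut at C4a–C4, C4–C3 and O1–C2. A palladium–phosphine catalyst under carbonylative conditions with a secondary amine would join 2-iodo-6-[(2S)-5-methyl-2-(prop-1-en-2-yl)hex-4-en-1-yl]-3,5-bis(triisopropylsilyloxy)phenol A3, one carbon from the gas phase and 1-ethynyl-2,4-bis(triisopropylsilyloxy)benzene A4. Carbonylative alkynylation and 6-endo oxa-Michael closure would give 8-lavandulyl-5,7,2',4'-tetrakis(triisopropylsilyloxy)flavone A5. This three-component annulation is a known reaction, so on precedent of the key step it is stronger than the chosen route. Against it, A5 has no oxygen at C3, and hydroxylating a flavone there in the presence of the side-chain diene excludes the usual epoxidizing oxidants. A3 already needs the side chain between two oxygens and the iodine at one defined carbon, so the regiochemical problem is moved into the starting material. The iodide is flanked on both sides and electron-rich, and 5-exo closure to an aurone competes. The chosen strategy offers the C8 regiochemistry by construction and has the C3 oxygen in place from the start, at the price of an unprecedented annulation.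

**Alternative 3:** Ring B is cut at C1'–C2' and C5'–C6'. Heating 2-ethynyl-3,5,7-tris(methoxymethoxy)-8-[(2S)-5-methyl-2-(prop-1-en-2-yl)hex-4-en-1-yl]-4H-chromen-4-one A6 with 1-methoxy-1,3-bis(trimethylsilyloxy)buta-1,3-diene A7 would give, after loss of the methoxy and silyl groups, the 3,5,7-tris(methoxymethyl) ether of the target A8. In its favour, such dienes are known to react with acceptor alkynes. The aromatization needs no angular leaving group, and the regiochemistry gives the 2',4'-hydroxyls. On simplicity of the aromatization it is stronger than the chosen key step. Against it, it constructs the ring that is easiest to buy. A6 must already contain ring A with the side chain at C8 and the 3-oxygen, so the hard part is untouched and a long linear sequence precedes the key step. The alkyne is activated only through C2=C3. The three acetals of A8 have to be removed by acid next to the acid-sensitive 1,5-diene and the 7-hydroxyl. The chosen strategy uses the same diene logic on the ring where the regiochemical problem lies.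

Key step: step 11

Assumption: (R)-lavandulol 11 is purchased in enantioenriched form; no step touches its stereocentre, so its optical purity is carried into 23.

Remark: 5 and 6 are racemic or mixtures of stereoisomers whose stereocentres disappear in step 4; 16 and 18 are used as E/Z mixtures, since the geometry is lost on aromatization.

## Route

Step 1
Reactants: 1 2,4-dihydroxybenzaldehyde
Product: 2 2,4-bis(methoxymethoxy)benzaldehyde
Conditions: MOMCl, i-Pr2NEt, CH2Cl2, 0 °C → 40 °C
Reagents that add atoms: chloromethyl methyl ether, COCCl
Why: O-alkylation of both phenols as methoxymethyl acetals; the acetals survive the organolithium and the oxidation and are cleaved in the acid of step 4, so no separate deprotection is spent on them.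

Step 2
Reactants: 3 3-bromofuran; 2 2,4-bis(methoxymethoxy)benzaldehyde
Product: 5 (3-bromofuran-2-yl)[2,4-bis(methoxymethoxy)phenyl]methanol (racemic), via 3-bromo-2-lithiofuran 4 (not isolated)
Conditions: LiN(i-Pr)2, THF, −78 °C; then 2, −78 → −40 °C; aq. NH4Cl
Reagents that add atoms: none
Why: Directed deprotonation of 3-bromofuran at C2, between oxygen and bromine, followed by 1,2-addition of the furyllithium to the aldehyde at low temperature, where halogen migration does not compete; the new carbinol centre is racemic and is destroyed in step 4.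

Step 3
Reactants: 5 (3-bromofuran-2-yl)[2,4-bis(methoxymethoxy)phenyl]methanol
Product: 6 4-bromo-2-[2,4-bis(methoxymethoxy)phenyl]-6-hydroxy-2H-pyran-3(6H)-one (mixture of stereoisomers)
Conditions: VO(acac)2 (cat.), t-BuOOH, CH2Cl2, 0 °C → rt
Reagents that add atoms: tert-butyl hydroperoxide, CC(C)(C)OO
Why: Achmatowicz rearrangement: hydroxyl-directed oxidation of the furan and ring expansion to the pyranone hemiacetal, in which the furan C3 bromine becomes the vinylic bromine at C4; the neutral vanadium–hydroperoxide system should spare the acid-labile benzylic carbinol and the electron-rich aryl ring.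

Step 4
Reactants: 6 4-bromo-2-[2,4-bis(methoxymethoxy)phenyl]-6-hydroxy-2H-pyran-3(6H)-one
Product: 7 2-(2,4-dihydroxyphenyl)-3-hydroxy-4H-pyran-4-one
Conditions: 2 M HCl, MeOH–H2O, 65 °C
Reagents that add atoms: water, O
Why: Acid-mediated aromatization of a 4-halo-6-hydroxy-2H-pyran-3(6H)-one to a 3-hydroxy-4-pyranone, the closing stage of maltol-type γ-pyrone syntheses: loss of the anomeric hydroxyl and of H-2 leads to a pyrylium stage at which water displaces bromide at C4, so the bromine supplies the oxidation level that an isomerization alone lacks. The methoxymethyl acetals are cleaved in the same medium, with methanol trapping the formaldehyde.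

Step 5
Reactants: 7 2-(2,4-dihydroxyphenyl)-3-hydroxy-4H-pyran-4-one
Product: 8 2-[2,4-bis(acetyloxy)phenyl]-4-oxo-4H-pyran-3-yl acetate
Conditions: Ac2O, pyridine, DMAP (cat.), 0 °C → rt
Reagents that add atoms: acetic anhydride, CC(=O)OC(C)=O
Why: Exhaustive O-acetylation under nucleophilic catalysis; the acetates turn the aryl ring from the most into the least nucleophilic π-system of the molecule and lower the electron density of the pyranone, which steps 6 and 11 both need.

Step 6
Reactants: 8 2-[2,4-bis(acetyloxy)phenyl]-4-oxo-4H-pyran-3-yl acetate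
Product: 10 2-[2,4-bis(acetyloxy)phenyl]-5-bromo-4-oxo-4H-pyran-3-yl acetate, via 5,6-dibromo-5,6-dihydropyranone 9 (not isolated)
Conditions: Br2, CH2Cl2, 0 °C; then Et3N, 0 °C → rt
Reagents that add atoms: bromine, BrBr
Why: Bromine addition across the enol-ether C5=C6 bond and amine-induced loss of HBr through the enolizable C5–H, the addition–elimination route used for 3-bromo-4-pyranones and 3-bromochromones, should place bromine only at C5; C6 carries the ring oxygen and the bis(acetyloxy)phenyl ring is too deactivated to compete.

Step 7
Reactants: 11 (R)-lavandulol, (2R)-5-methyl-2-(prop-1-en-2-yl)hex-4-en-1-ol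
Product: 12 (R)-lavandulyl iodide, (2R)-1-iodo-5-methyl-2-(prop-1-en-2-yl)hex-4-ene
Conditions: I2, PPh3, imidazole, CH2Cl2, 0 °C → rt
Reagents that add atoms: iodine, II
Why: Appel-type iodination of the primary alcohol; substitution takes place at CH2, so the neighbouring stereocentre keeps its configuration.

Step 8
Reactants: 13 methyl acetoacetate; 12 (R)-lavandulyl iodide
Product: 15 methyl (6R)-9-methyl-3-oxo-6-(prop-1-en-2-yl)dec-8-enoate, via methyl acetoacetate dianion 14 (not isolated)
Conditions: NaH, THF, 0 °C; n-BuLi, 0 °C; then 12, DMPU, 0 °C → rt; 1 M HCl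
Reagents that add atoms: none
Why: γ-Alkylation of the acetoacetate dianion at its more basic terminal carbon by SN2 on the primary iodide; the stereocentre is β to the reacting carbon and is not involved, and the polar cosolvent favours substitution over elimination.

Step 9
Reactants: 15 methyl (6R)-9-methyl-3-oxo-6-(prop-1-en-2-yl)dec-8-enoate
Product: 16 methyl (6R)-9-methyl-6-(prop-1-en-2-yl)-3-(trimethylsilyloxy)deca-2,8-dienoate
Conditions: TMSCl, Et3N, toluene, rt
Reagents that add atoms: chlorotrimethylsilane, C[Si](C)(C)Cl
Why: Soft enolization and O-silylation of the β-keto ester to the 3-silyloxy enoate, the standard first stage towards 1-alkoxy-1,3-bis(silyloxy)dienes.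

Step 10
Reactants: 16 methyl (6R)-9-methyl-6-(prop-1-en-2-yl)-3-(trimethylsilyloxy)deca-2,8-dienoate
Product: 18 (6S)-1-methoxy-9-methyl-6-(prop-1-en-2-yl)-1,3-bis(trimethylsilyloxy)deca-1,3,8-triene, via lithium dienolate 17 (not isolated)
Conditions: LiN(i-Pr)2, THF, −78 °C; TMSCl, −78 °C → rt
Reagents that add atoms: chlorotrimethylsilane, C[Si](C)(C)Cl
Why: Kinetic γ-deprotonation of the silyloxy enoate to the extended ester enolate and O-silylation give the 4-alkylated diene, which is moisture-sensitive and used at once; the descriptor changes from R to S only because the branch priorities change.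

Step 11
Reactants: 10 2-[2,4-bis(acetyloxy)phenyl]-5-bromo-4-oxo-4H-pyran-3-yl acetate; 18 (6S)-1-methoxy-9-methyl-6-(prop-1-en-2-yl)-1,3-bis(trimethylsilyloxy)deca-1,3,8-triene
Product: 22 2-[2,4-bis(acetyloxy)phenyl]-5,7-dihydroxy-8-[(2S)-5-methyl-2-(prop-1-en-2-yl)hex-4-en-1-yl]-4-oxo-4H-chromen-3-yl acetate, via 4-silyloxypyrylium triflate 19 (not isolated), via angular bromo cycloadduct 20 (not isolated), via 5,7-bis(trimethylsilyl) ether 21 (not isolated)
Conditions: TMSOTf, 2,6-di-tert-butyl-4-methylpyridine, CH2Cl2, 0 °C → rt; then 18, −78 → 0 °C; then Et3N, 0 °C → rt; citric acid, MeOH–H2O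
Reagents that add atoms: none
Why: Proposed new method: O-silylation of the pyranone carbonyl of 10 should give pyrylium salt 19, which turns the sluggish vinylogous ester into a strong electrophile whose only unsubstituted α-position is C6 (future C8a); the side-chain-bearing terminus C4 of 18, its most nucleophilic carbon, should add there (vinylogous Mukaiyama–Michael step, C8–C8a), and the 2H-pyran enol silane so formed should close through its bromine-bearing carbon onto the dialkoxycarbenium carbon left from the ketene acetal (6-(enolexo)-exo-trig, C4a–C5), which completes ring A by a stepwise, polar [4+2] annulation and gives 20. The closest known reaction types are the additions and tandem annulations of silyloxydienes with 4-silyloxybenzopyrylium triflates made from chromones and the cycloaddition–aromatization of 1-alkoxy-1,3-bis(silyloxy)dienes with halo-quinones, neither of which has been shown on a monocyclic 5-halo-4-pyranone. In 20 the angular bromine and H-8a are cis, so an anti E2 elimination is not available; the silyl triflate should therefore first ionize the C5 ketal so that the methoxy group leaves with H-8, and the resulting 4a,8a-dihydroarene should then lose bromide and H-8a under Et3N, through a pentadienyl (arenium) cation or a syn elimination driven by aromatization, to give 21. Bromine on C4a also means that no enolate can form at that carbon, which blocks the retro-oxa-Michael opening of the pyran ring to which such adducts are otherwise prone. The step needs regioselectivity only, and the substrates secure it: the alkylated diene terminus can meet only C6 of the pyrylium and the ketene-acetal carbon only C5, so the side chain ends at C8 and the free hydroxyls at C5 and C7. The four sp3 centres of 20 are erased on aromatization and the side-chain stereocentre, two bonds from the reacting carbon, is not touched; the hindered pyridine keeps the medium free of triflic acid so that the 1,5-diene is not protonated. Mild acidic methanolysis on work-up should cleave the two aryl trimethylsilyl ethers of 21 and leave the three acetates.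

Step 12
Reactants: 22 2-[2,4-bis(acetyloxy)phenyl]-5,7-dihydroxy-8-[(2S)-5-methyl-2-(prop-1-en-2-yl)hex-4-en-1-yl]-4-oxo-4H-chromen-3-yl acetate
Product: 23 2-(2,4-dihydroxyphenyl)-3,5,7-trihydroxy-8-[(2S)-5-methyl-2-(prop-1-en-2-yl)hex-4-en-1-yl]-4H-chromen-4-one (target)
Conditions: K2CO3, MeOH (degassed), 0 °C; then 1 M HCl
Reagents that add atoms: none
Why: Base-mediated methanolysis of the enol and aryl acetates; no strong acid, fluoride or hydrogen is involved, so the 1,5-diene and the stereocentre are safe, and exclusion of air with prompt acidification protects the electron-rich flavonol.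

## Compound list

1 | 2,4-dihydroxybenzaldehyde | O=Cc1ccc(O)cc1O | starting material
2 | 2,4-bis(methoxymethoxy)benzaldehyde | O=Cc1ccc(OCOC)cc1OCOC | intermediate
3 | 3-bromofuran | Brc1ccoc1 | starting material
4 | 3-bromo-2-lithiofuran | [Li]c1occc1Br | intermediate (not isolated)
5 | (3-bromofuran-2-yl)[2,4-bis(methoxymethoxy)phenyl]methanol (racemic) | OC(c1occc1Br)c1ccc(OCOC)cc1OCOC | intermediate
6 | 4-bromo-2-[2,4-bis(methoxymethoxy)phenyl]-6-hydroxy-2H-pyran-3(6H)-one (mixture of stereoisomers) | O=C1C(Br)=CC(O)OC1c1ccc(OCOC)cc1OCOC | intermediate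
7 | 2-(2,4-dihydroxyphenyl)-3-hydroxy-4H-pyran-4-one | O=c1ccoc(-c2ccc(O)cc2O)c1O | intermediate
8 | 2-[2,4-bis(acetyloxy)phenyl]-4-oxo-4H-pyran-3-yl acetate | O=c1ccoc(-c2ccc(OC(C)=O)cc2OC(C)=O)c1OC(C)=O | intermediate
9 | 2-[2,4-bis(acetyloxy)phenyl]-5,6-dibromo-4-oxo-5,6-dihydro-4H-pyran-3-yl acetate | O=C1C(Br)C(Br)OC(-c2ccc(OC(C)=O)cc2OC(C)=O)=C1OC(C)=O | intermediate (not isolated)
10 | 2-[2,4-bis(acetyloxy)phenyl]-5-bromo-4-oxo-4H-pyran-3-yl acetate | O=c1c(Br)coc(-c2ccc(OC(C)=O)cc2OC(C)=O)c1OC(C)=O | intermediate
11 | (R)-lavandulol, (2R)-5-methyl-2-(prop-1-en-2-yl)hex-4-en-1-ol | C=C(C)[C@@H](CC=C(C)C)CO | starting material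
12 | (R)-lavandulyl iodide, (2R)-1-iodo-5-methyl-2-(prop-1-en-2-yl)hex-4-ene | C=C(C)[C@@H](CC=C(C)C)CI | intermediate
13 | methyl acetoacetate | COC(=O)CC(C)=O | starting material
14 | methyl acetoacetate dianion (sodium lithium salt) | [Na+].[Li+].[CH2-]C(=O)[CH-]C(=O)OC | intermediate (not isolated)
15 | methyl (6R)-9-methyl-3-oxo-6-(prop-1-en-2-yl)dec-8-enoate | C=C(C)[C@@H](CC=C(C)C)CCC(=O)CC(=O)OC | intermediate
16 | methyl (6R)-9-methyl-6-(prop-1-en-2-yl)-3-(trimethylsilyloxy)deca-2,8-dienoate | C=C(C)[C@@H](CC=C(C)C)CCC(O[Si](C)(C)C)=CC(=O)OC | intermediate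
17 | lithium (6S)-1-methoxy-9-methyl-6-(prop-1-en-2-yl)-3-(trimethylsilyloxy)deca-1,3,8-trien-1-olate | [Li+].C=C(C)[C@@H](CC=C(C)C)CC=C(O[Si](C)(C)C)C=C(OC)[O-] | intermediate (not isolated)
18 | (6S)-1-methoxy-9-methyl-6-(prop-1-en-2-yl)-1,3-bis(trimethylsilyloxy)deca-1,3,8-triene | C=C(C)[C@@H](CC=C(C)C)CC=C(O[Si](C)(C)C)C=C(OC)O[Si](C)(C)C | intermediate
19 | 3-(acetyloxy)-2-[2,4-bis(acetyloxy)phenyl]-5-bromo-4-(trimethylsilyloxy)pyrylium trifluoromethanesulfonate | C[Si](C)(C)Oc1c(Br)c[o+]c(-c2ccc(OC(C)=O)cc2OC(C)=O)c1OC(C)=O.[O-]S(=O)(=O)C(F)(F)F | intermediate (not isolated)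
20 | 2-[2,4-bis(acetyloxy)phenyl]-4a-bromo-5-methoxy-8-[(2S)-5-methyl-2-(prop-1-en-2-yl)hex-4-en-1-yl]-4-oxo-5,7-bis(trimethylsilyloxy)-4a,5,8,8a-tetrahydro-4H-chromen-3-yl acetate (ring stereocentres undefined) | C=C(C)[C@@H](CC=C(C)C)CC1C(O[Si](C)(C)C)=CC(OC)(O[Si](C)(C)C)C2(Br)C(=O)C(OC(C)=O)=C(c3ccc(OC(C)=O)cc3OC(C)=O)OC12 | intermediate (not isolated)
21 | 2-[2,4-bis(acetyloxy)phenyl]-8-[(2S)-5-methyl-2-(prop-1-en-2-yl)hex-4-en-1-yl]-4-oxo-5,7-bis(trimethylsilyloxy)-4H-chromen-3-yl acetate | C=C(C)[C@@H](CC=C(C)C)Cc1c(O[Si](C)(C)C)cc(O[Si](C)(C)C)c2c(=O)c(OC(C)=O)c(-c3ccc(OC(C)=O)cc3OC(C)=O)oc12 | intermediate (not isolated)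
22 | 2-[2,4-bis(acetyloxy)phenyl]-5,7-dihydroxy-8-[(2S)-5-methyl-2-(prop-1-en-2-yl)hex-4-en-1-yl]-4-oxo-4H-chromen-3-yl acetate | C=C(C)[C@@H](CC=C(C)C)Cc1c(O)cc(O)c2c(=O)c(OC(C)=O)c(-c3ccc(OC(C)=O)cc3OC(C)=O)oc12 | intermediate
23 | 2-(2,4-dihydroxyphenyl)-3,5,7-trihydroxy-8-[(2S)-5-methyl-2-(prop-1-en-2-yl)hex-4-en-1-yl]-4H-chromen-4-one | C=C(C)[C@@H](CC=C(C)C)Cc1c(O)cc(O)c2c(=O)c(O)c(-c3ccc(O)cc3O)oc12 | target

## Step count and risk

Total: 12 steps. Longest linear sequence: 8 steps (steps 1–6, 11 and 12, from 1). The diene branch (steps 7–10) joins at step 11.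

**Step 11 (key step, new method).** Three processes are most likely to go wrong.
- The sequence may stop after the first C–C bond, giving a conjugate adduct without ring closure.
- The pyran ring may open, either by β-elimination of O1 once negative charge builds up at C8 or by Lewis-acid ionization of the C8a–O1 bond in the dihydroarene. Bromine would then be lost as an electrophile and the ring oxygen would be misplaced.
- The side-chain 1,5-diene may undergo acid-induced cyclization if triflic acid is not fully scavenged.

Within the strategy, the halogen could be replaced by a group that leaves through a thermal syn pathway, but that is no better precedented. The fallback therefore uses known reactions. It sets out from iodide 12 and rejoins the route at 23. Zinc insertion (Zn, LiCl, THF, 40 °C) gives [(2R)-5-methyl-2-(prop-1-en-2-yl)hex-4-en-1-yl]zinc iodide F1. Commercial morin is converted with MOMCl and NaH in DMF into 2-[2,4-bis(methoxymethoxy)phenyl]-3,5,7-tris(methoxymethoxy)-4H-chromen-4-one F2. NIS in DMF should iodinate ring A of F2 to the 8-iodide F3; C8 is the usual site of halogenation in fully etherified 5,7-dioxygenated flavones, and the site has to be proved before use. Negishi coupling of F3 with F1 (Pd(OAc)2, SPhos, THF, 50 °C) gives the pentakis(methoxymethyl) ether of the target F4, and HCl in methanol at room temperature frees 23. This fallback gives up the built-in regiocontrol and ends with an acid step that the side chain has to survive.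

**Step 4.** The freed resorcinol ring may be attacked by the cationic intermediates or by released formaldehyde, leading to oligomers, and hydrolysis of the vinylic bromide may stay incomplete. The fallback avoids the furan route, including step 3. It sets out from aldehyde 2 and rejoins at 7. ZnCl2-promoted hetero-Diels–Alder reaction of 2 with 1-methoxy-3-(trimethylsilyloxy)buta-1,3-diene and mild acid work-up give 2-[2,4-bis(methoxymethoxy)phenyl]-2,3-dihydro-4H-pyran-4-one F5. Rubottom oxidation at C3 (LiN(SiMe3)2, TMSCl; then mCPBA) gives 2-[2,4-bis(methoxymethoxy)phenyl]-3-hydroxy-2,3-dihydro-4H-pyran-4-one F6. Dess–Martin oxidation and enolization give 2-[2,4-bis(methoxymethoxy)phenyl]-3-hydroxy-4H-pyran-4-one F7, and HCl in methanol at room temperature removes the acetals to give 7.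

**Step 6.** Bromine addition to the electron-poor pyranone may be slow, so that substitution on the aryl ring or cleavage of the enol acetate by the HBr formed takes over. The fallback carries the halogen from the start. It sets out from aldehyde 2 and rejoins at 10. 3,4-Dibromofuran is deprotonated at C2 with LiN(i-Pr)2 and added to 2 to give (3,4-dibromofuran-2-yl)[2,4-bis(methoxymethoxy)phenyl]methanol F8. Achmatowicz rearrangement gives 4,5-dibromo-2-[2,4-bis(methoxymethoxy)phenyl]-6-hydroxy-2H-pyran-3(6H)-one F9. Hot aqueous methanolic HCl, in which only the C4 bromine of the pyrylium stage is open to hydrolysis, gives 5-bromo-2-(2,4-dihydroxyphenyl)-3-hydroxy-4H-pyran-4-one F10. Acetylation (Ac2O, pyridine) gives 10.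

**Step 8.** The strongly basic dianion may cause E2 elimination of the β-branched iodide, whose β-hydrogen is allylic, instead of substitution. The fallback uses a softer nucleophile. It sets out from iodide 12 and rejoins at 15. Alkylation of dimethyl malonate (NaH, DMF, 60 °C) gives dimethyl 2-[(2S)-5-methyl-2-(prop-1-en-2-yl)hex-4-en-1-yl]propanedioate F11. Saponification and thermal decarboxylation give (4R)-7-methyl-4-(prop-1-en-2-yl)oct-6-enoic acid F12. Activation with carbonyldiimidazole and acylation of KO2CCH2CO2Me in the presence of MgCl2 and Et3N, with decarboxylation on work-up, give 15.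

## Further compounds

F1 | step 11 | [(2R)-5-methyl-2-(prop-1-en-2-yl)hex-4-en-1-yl]zinc iodide | C=C(C)[C@@H](CC=C(C)C)C[Zn]I
F2 | step 11 | 2-[2,4-bis(methoxymethoxy)phenyl]-3,5,7-tris(methoxymethoxy)-4H-chromen-4-one | COCOc1ccc(-c2oc3cc(OCOC)cc(OCOC)c3c(=O)c2OCOC)c(OCOC)c1
F3 | step 11 | 2-[2,4-bis(methoxymethoxy)phenyl]-8-iodo-3,5,7-tris(methoxymethoxy)-4H-chromen-4-one | COCOc1ccc(-c2oc3c(I)c(OCOC)cc(OCOC)c3c(=O)c2OCOC)c(OCOC)c1
F4 | step 11 | 2-[2,4-bis(methoxymethoxy)phenyl]-3,5,7-tris(methoxymethoxy)-8-[(2S)-5-methyl-2-(prop-1-en-2-yl)hex-4-en-1-yl]-4H-chromen-4-one | C=C(C)[C@@H](CC=C(C)C)Cc1c(OCOC)cc(OCOC)c2c(=O)c(OCOC)c(-c3ccc(OCOC)cc3OCOC)oc12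
F5 | step 4 | 2-[2,4-bis(methoxymethoxy)phenyl]-2,3-dihydro-4H-pyran-4-one (racemic) | O=C1C=COC(c2ccc(OCOC)cc2OCOC)C1
F6 | step 4 | 2-[2,4-bis(methoxymethoxy)phenyl]-3-hydroxy-2,3-dihydro-4H-pyran-4-one (racemic) | O=C1C=COC(c2ccc(OCOC)cc2OCOC)C1O
F7 | step 4 | 2-[2,4-bis(methoxymethoxy)phenyl]-3-hydroxy-4H-pyran-4-one | O=c1ccoc(-c2ccc(OCOC)cc2OCOC)c1O
F8 | step 6 | (3,4-dibromofuran-2-yl)[2,4-bis(methoxymethoxy)phenyl]methanol (racemic) | OC(c1occ(Br)c1Br)c1ccc(OCOC)cc1OCOC
F9 | step 6 | 4,5-dibromo-2-[2,4-bis(methoxymethoxy)phenyl]-6-hydroxy-2H-pyran-3(6H)-one (mixture of stereoisomers) | O=C1C(Br)=C(Br)C(O)OC1c1ccc(OCOC)cc1OCOC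
F10 | step 6 | 5-bromo-2-(2,4-dihydroxyphenyl)-3-hydroxy-4H-pyran-4-one | O=c1c(Br)coc(-c2ccc(O)cc2O)c1O
F11 | step 8 | dimethyl 2-[(2S)-5-methyl-2-(prop-1-en-2-yl)hex-4-en-1-yl]propanedioate | C=C(C)[C@@H](CC=C(C)C)CC(C(=O)OC)C(=O)OC
F12 | step 8 | (4R)-7-methyl-4-(prop-1-en-2-yl)oct-6-enoic acid | C=C(C)[C@@H](CC=C(C)C)CCC(=O)O
A1 | alternative 1 | 3-(prop-1-en-2-yl)cyclobutan-1-one | C=C(C)C1CC(=O)C1
A2 | alternative 1 | (4R)-4-(prop-1-en-2-yl)oxolan-2-one | C=C(C)[C@H]1CC(=O)OC1
A3 | alternative 2 | 2-iodo-6-[(2S)-5-methyl-2-(prop-1-en-2-yl)hex-4-en-1-yl]-3,5-bis(triisopropylsilyloxy)phenol | C=C(C)[C@@H](CC=C(C)C)Cc1c(O)c(I)c(O[Si](C(C)C)(C(C)C)C(C)C)cc1O[Si](C(C)C)(C(C)C)C(C)C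
A4 | alternative 2 | 1-ethynyl-2,4-bis(triisopropylsilyloxy)benzene | C#Cc1ccc(O[Si](C(C)C)(C(C)C)C(C)C)cc1O[Si](C(C)C)(C(C)C)C(C)C
A5 | alternative 2 | 8-[(2S)-5-methyl-2-(prop-1-en-2-yl)hex-4-en-1-yl]-5,7-bis(triisopropylsilyloxy)-2-[2,4-bis(triisopropylsilyloxy)phenyl]-4H-chromen-4-one | C=C(C)[C@@H](CC=C(C)C)Cc1c(O[Si](C(C)C)(C(C)C)C(C)C)cc(O[Si](C(C)C)(C(C)C)C(C)C)c2c(=O)cc(-c3ccc(O[Si](C(C)C)(C(C)C)C(C)C)cc3O[Si](C(C)C)(C(C)C)C(C)C)oc12
A6 | alternative 3 | 2-ethynyl-3,5,7-tris(methoxymethoxy)-8-[(2S)-5-methyl-2-(prop-1-en-2-yl)hex-4-en-1-yl]-4H-chromen-4-one | C=C(C)[C@@H](CC=C(C)C)Cc1c(OCOC)cc(OCOC)c2c(=O)c(OCOC)c(C#C)oc12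
A7 | alternative 3 | 1-methoxy-1,3-bis(trimethylsilyloxy)buta-1,3-diene | C=C(O[Si](C)(C)C)C=C(OC)O[Si](C)(C)C
A8 | alternative 3 | 2-(2,4-dihydroxyphenyl)-3,5,7-tris(methoxymethoxy)-8-[(2S)-5-methyl-2-(prop-1-en-2-yl)hex-4-en-1-yl]-4H-chromen-4-one | C=C(C)[C@@H](CC=C(C)C)Cc1c(OCOC)cc(OCOC)c2c(=O)c(OCOC)c(-c3ccc(O)cc3O)oc12
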